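**Retrosynthetic overview**
1. Target ⇐ oxepane closure (C16–O–C3: primary triflate displaced by the tertiary C3–OH) ⇐ hydroboration of the C14 isopropenyl group of tricycle 28.
2. 28 ⇐ ring-closing metathesis (C6=C7, oxonene) ⇐ C9 methallylation of a lactol acetate ⇐ bicyclic keto lactone 20 (after Wittig methylenation and C11 reduction).
3. Key step: the γ-lactone (future C2–O–C9 tetrahydrofuran) and the cyclohexanone are formed together from acyclic aldehyde 9 by acylketene esterification, Knoevenagel condensation and a [5+1] double Michael addition of tert-butyl acetoacetate.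
4. 9 ⇐ Sharpless epoxidation of (Z)-allylic alcohol 5 and C3-selective epoxide opening (sets C2 and C3) ⇐ Negishi coupling.
5. Ring order: lactone + cyclohexane (one operation) → oxonene → oxepane.

Assumption: asbestinin numbering is used for every intermediate (cyclohexane C1/C10/C11/C12/C13/C14, ether bridge C2–O–C9, quaternary C3, chain C4–C8, side chain C15/C16); β is the cyclohexane face carrying C2 and C9; 4 and 25 are taken as commercial.

**Route**

Step 1
Reactants: 1 but-2-yn-1-ol
Product: 3 (Z)-3-iodobut-2-en-1-ol, via cyclic vinylalanate 2 (not isolated)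
Conditions: Red-Al (1.6 equiv), THF, 0 °C → rt; then I2, −78 → 0 °C
Reagents that add atoms: iodine, II
Why: Alkoxide-directed trans-hydroalumination of the propargylic alcohol puts Al on C3 anti to the new C2–H, and iodinolysis of the C–Al bond with retention fixes the Z geometry (hydroalumination–iodination).

Step 2
Reactants: 3 (Z)-3-iodobut-2-en-1-ol; 4 but-3-en-1-ylzinc bromide
Product: 5 (Z)-3-methylhepta-2,6-dien-1-ol
Conditions: 4 (1.5 equiv), PdCl2(dppf) (3 mol %), THF, rt
Reagents that add atoms: none
Why: Negishi sp2–sp3 cross-coupling proceeds with retention of alkene geometry, so the butenyl chain ends up cis to CH2OH.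

Step 3
Reactants: 5 (Z)-3-methylhepta-2,6-dien-1-ol
Product: 6 [(2S,3R)-3-(but-3-en-1-yl)-3-methyloxiran-2-yl]methanol
Conditions: Ti(OiPr)4 (10 mol %), L-(+)-DET (12 mol %), t-BuOOH, 4 Å MS, CH2Cl2, −20 °C
Reagents that add atoms: tert-butyl hydroperoxide, CC(C)(C)OO
Why: Sharpless asymmetric epoxidation with L-(+)-tartrate gives the (2S,3R) epoxide, setting the C2–O bond (future THF oxygen) and, after inversion in step 4, C3.

Step 4
Reactants: 6 [(2S,3R)-3-(but-3-en-1-yl)-3-methyloxiran-2-yl]methanol; 7 4-methoxybenzyl alcohol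
Product: 8 (2S,3S)-3-[(4-methoxybenzyl)oxy]-3-methylhept-6-ene-1,2-diol
Conditions: 7 (5 equiv), BF3·OEt2 (10 mol %), CH2Cl2, −30 °C
Reagents that add atoms: none
Why: Lewis acid-catalysed epoxide alcoholysis occurs at the tertiary, cation-stabilising C3 with inversion (borderline SN2), leaving the C2–O bond untouched and masking the C3 oxygen as a PMB ether.

Step 5
Reactants: 8 (2S,3S)-3-[(4-methoxybenzyl)oxy]-3-methylhept-6-ene-1,2-diol
Product: 9 (2R,3S)-2-hydroxy-3-[(4-methoxybenzyl)oxy]-3-methylhept-6-enal
Conditions: TEMPO (10 mol %), PhI(OAc)2 (1.1 equiv), CH2Cl2, rt; used crude at once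
Reagents that add atoms: none
Why: Oxoammonium (TEMPO) oxidation is selective for the primary over the secondary alcohol and is mild enough not to epimerise C2.

Step 6
Reactants: 10 Meldrum's acid; 11 methacryloyl chloride
Product: 12 5-(1-hydroxy-2-methylprop-2-en-1-ylidene)-2,2-dimethyl-1,3-dioxane-4,6-dione
Conditions: pyridine (2 equiv), CH2Cl2, 0 °C → rt
Reagents that add atoms: none
Why: C-acylation of Meldrum's acid gives the acyl Meldrum's acid, a thermal precursor of the acylketene used in step 7.

Step 7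
Reactants: 9 (2R,3S)-2-hydroxy-3-[(4-methoxybenzyl)oxy]-3-methylhept-6-enal; 12 5-(1-hydroxy-2-methylprop-2-en-1-ylidene)-2,2-dimethyl-1,3-dioxane-4,6-dione; 13 tert-butyl acetoacetate
Product: 18 cis-fused bicyclic keto lactone tert-butyl ester (C14 epimers), via acylketene 14 (not isolated), via keto ester 15 (not isolated), via butenolide 16 (not isolated), via Michael adduct 17 (not isolated)
Conditions: 12 (1.05 equiv), PhMe, 80 °C; piperidinium acetate (10 mol %), rt; then 13 (1.1 equiv), Cs2CO3 (20 mol %), MeCN, 0 °C → rt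
Reagents that add atoms: none
Why: Proposed new method: thermolysis of 12 releases acylketene 14, which acylates the only free hydroxyl of 9 (15); intramolecular Knoevenagel condensation closes the γ-lactone (16), whose doubly activated C1 takes up the acetoacetate anion anti to the bulky C3 substituent (17); the new β-keto ester carbanion then closes the cyclohexanone by 6-endo-trig Michael addition onto the methacryloyl CH2 (a [5+1] double Michael annulation of a cross-conjugated dienone), with C10 settling cis-fused and C12 set by protonation of the C11–C12 enolate from the convex face; the closest known reactions are alcohol trapping of acylketenes from acyl Meldrum's acids, butenolide formation by intramolecular Knoevenagel condensation, and base-mediated double Michael addition of β-keto esters to divinyl ketones.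

Step 8
Reactants: 18 cis-fused bicyclic keto lactone tert-butyl ester
Product: 20 14α-acetyl keto lactone with free C3–OH, via keto acid 19 (not isolated)
Conditions: TFA/CH2Cl2 (1:4), anisole, 0 °C → rt; then PhMe, 80 °C; then DBU (1.5 equiv), CH2Cl2, rt, AcOH quench
Reagents that add atoms: none
Why: Acidolysis removes the tert-butyl ester and the PMB ether, β-keto acid 19 decarboxylates on warming, and base equilibration α to the acetyl group places it equatorial, trans to the C1–C2 bond (14α), in the enolised keto lactone.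

Step 9
Reactants: 20 14α-acetyl keto lactone
Product: 21 14α-isopropenyl keto lactone
Conditions: Ph3PCH3Br/KOtBu (3.5 equiv each), THF, 0 °C → rt
Reagents that add atoms: methylidenetriphenylphosphorane, C=P(c1ccccc1)(c1ccccc1)c1ccccc1
Why: Wittig methylenation takes only the methyl ketone because the β-keto lactone is deprotonated to its unreactive enolate by the first equivalent of ylide, which also shields C12 from epimerisation.

Step 10
Reactants: 21 14α-isopropenyl keto lactone
Product: 22 11β-hydroxy lactone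
Conditions: NaBH4, MeOH, −20 °C
Reagents that add atoms: none
Why: Borohydride reduction of the β-keto lactone: hydride attacks C11 from the convex face, anti to the cis-fused lactone and the 12β-methyl group, giving the 11β-alcohol.

Step 11
Reactants: 22 11β-hydroxy lactone
Product: 24 C9 lactol acetate 11β-acetate, via lactol aluminate 23 (not isolated)
Conditions: DIBAL-H (3.5 equiv), CH2Cl2, −78 °C; then pyridine, DMAP, Ac2O, −78 → −20 °C
Reagents that add atoms: acetic anhydride, CC(=O)OC(C)=O
Why: DIBAL reduction of the lactone with in situ acetylation of the aluminium alkoxides (reductive acetylation) gives the anomeric acetate and installs the C11 acetate of the target, while the tertiary C3 alkoxide is not acylated at low temperature.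

Step 12
Reactants: 24 C9 lactol acetate 11β-acetate; 25 trimethyl(2-methylprop-2-en-1-yl)silane
Product: 27 2,9-cis C9-methallyl tetrahydrofuran, via oxocarbenium ion 26 (not isolated)
Conditions: 25 (3 equiv), BF3·OEt2 (2 equiv), CH2Cl2, −78 °C
Reagents that add atoms: none
Why: Hosomi–Sakurai C-glycosylation: BF3 ionises the anomeric acetate and the allylsilane attacks the convex face of the oxocarbenium ion, anti to the cis-fused cyclohexane, which sets C9 cis to the C2 substituent.

Step 13
Reactants: 27 2,9-cis C9-methallyl tetrahydrofuran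
Product: 28 tricyclic (Z)-oxonene with 14α-isopropenyl
Conditions: Grubbs II (10 mol %), CH2Cl2 (2 mM), 40 °C
Reagents that add atoms: none
Why: Ring-closing metathesis between the monosubstituted butenyl alkene (initiation site) and the unhindered methallyl group on the same THF face closes the nine-membered ether, the ring enforcing the Z trisubstituted alkene; the α-branched isopropenyl group is a poor metathesis partner.

Step 14
Reactants: 28 tricyclic (Z)-oxonene with 14α-isopropenyl
Product: 30 tricyclic C3,C16-diol (15R), via alkylborane 29 (not isolated)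
Conditions: 9-BBN (3 equiv), THF, 0 °C → rt; then NaBO3·4H2O, H2O, rt
Reagents that add atoms: sodium perborate, [Na+].OO[B-](O)(O)O
Why: Hydroboration–oxidation with 9-BBN takes the 1,1-disubstituted alkene in preference to the trisubstituted ring alkene, and the borane adds anti to the larger allylic substituent (C1) in the H-eclipsed conformer, giving 15R with the C15 methyl anti to C13.

Step 15
Reactants: 30 tricyclic C3,C16-diol
Product: 32 11-acetoxy-4-deoxyasbestinin D (target), via primary triflate 31 (not isolated)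
Conditions: Tf2O (1.2 equiv), 2,6-lutidine (3 equiv), CH2Cl2, −78 → 0 °C
Reagents that add atoms: none
Why: Chemoselective triflation of the primary alcohol and in situ 7-exo-tet displacement by the tertiary C3 hydroxyl (Williamson-type etherification) closes the oxepane without touching any stereocentre.

**Compound list**
1 | but-2-yn-1-ol | CC#CCO | starting material
2 | cyclic vinylalanate (sodium ate complex; Al on C3, ring through the alkoxide oxygen) | CC1=CCO[Al-]1(OCCOC)OCCOC.[Na+] | intermediate
3 | (Z)-3-iodobut-2-en-1-ol | C/C(I)=C/CO | intermediate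
4 | but-3-en-1-ylzinc bromide | C=CCC[Zn]Br | starting material
5 | (Z)-3-methylhepta-2,6-dien-1-ol | OC/C=C(/C)CCC=C | intermediate
6 | [(2S,3R)-3-(but-3-en-1-yl)-3-methyloxiran-2-yl]methanol | OC[C@@H]1O[C@]1(C)CCC=C | intermediate
7 | 4-methoxybenzyl alcohol | COc1ccc(CO)cc1 | starting material
8 | (2S,3S)-3-[(4-methoxybenzyl)oxy]-3-methylhept-6-ene-1,2-diol | OC[C@H](O)[C@@](C)(OCc1ccc(OC)cc1)CCC=C | intermediate
9 | (2R,3S)-2-hydroxy-3-[(4-methoxybenzyl)oxy]-3-methylhept-6-enal | O=C[C@H](O)[C@@](C)(OCc1ccc(OC)cc1)CCC=C | intermediate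
10 | Meldrum's acid (2,2-dimethyl-1,3-dioxane-4,6-dione) | CC1(C)OC(=O)CC(=O)O1 | starting material
11 | methacryloyl chloride | CC(=C)C(Cl)=O | starting material
12 | 5-(1-hydroxy-2-methylprop-2-en-1-ylidene)-2,2-dimethyl-1,3-dioxane-4,6-dione | CC(=C)C(O)=C1C(=O)OC(C)(C)OC1=O | intermediate
13 | tert-butyl acetoacetate | CC(=O)CC(=O)OC(C)(C)C | starting material
14 | (2-methylprop-2-enoyl)ketene | CC(=C)C(=O)C=C=O | intermediate
15 | 4-methyl-3-oxopent-4-enoate ester of the C2 hydroxyl of 9 | O=C[C@H](OC(=O)CC(=O)C(C)=C)[C@@](C)(OCc1ccc(OC)cc1)CCC=C | intermediate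
16 | (5S)-3-(2-methylprop-2-enoyl)furan-2(5H)-one carrying at C5 (= C2) the (S)-2-(PMB-oxy)hex-5-en-2-yl group (C3) | C=C(C)C(=O)C1=C[C@@H]([C@@](C)(OCc2ccc(OC)cc2)CCC=C)OC1=O | intermediate
17 | γ-lactone with the acetoacetate unit on C1 trans to the C3 group (C10 and C14 unassigned) | C=C(C)C(=O)C1[C@H](C(C(C)=O)C(=O)OC(C)(C)C)[C@@H]([C@@](C)(OCc2ccc(OC)cc2)CCC=C)OC1=O | intermediate
18 | cis-fused γ-lactone (C9=O, O–C2) / cyclohexanone (C11=O): 12β-methyl; C14 bearing acetyl and CO2tBu (epimers); C2 carrying the (S)-2-(PMB-oxy)hex-5-en-2-yl group trans to C14 | O=C1[C@H](C)CC(C(C)=O)(C(=O)OC(C)(C)C)[C@H]2[C@@H]1C(=O)O[C@@H]2[C@@](C)(OCc1ccc(OC)cc1)CCC=C | intermediate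
19 | keto acid: as 18 with C14–CO2H and free C3–OH | O=C1[C@H](C)CC(C(C)=O)(C(=O)O)[C@H]2[C@@H]1C(=O)O[C@@H]2[C@@](C)(O)CCC=C | intermediate
20 | cis-fused keto lactone: 12β-methyl, 14α-acetyl (trans to C2), C2 carrying the (S)-2-hydroxyhex-5-en-2-yl group | O=C1[C@H](C)C[C@@H](C(C)=O)[C@H]2[C@@H]1C(=O)O[C@@H]2[C@@](C)(O)CCC=C | intermediate
21 | as 20 with 14α-isopropenyl | O=C1[C@H](C)C[C@@H](C(C)=C)[C@H]2[C@@H]1C(=O)O[C@@H]2[C@@](C)(O)CCC=C | intermediate
22 | 11β-hydroxy lactone (OH cis to C9 and to 12β-Me) | O[C@@H]1[C@H](C)C[C@@H](C(C)=C)[C@H]2[C@@H]1C(=O)O[C@@H]2[C@@](C)(O)CCC=C | intermediate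
23 | tris(diisobutylaluminium) alkoxide of the lactol from 22 (C9 anomers) | CC(C)C[Al](CC(C)C)O[C@@H]1[C@H](C)C[C@@H](C(C)=C)[C@H]2[C@@H]1C(O[Al](CC(C)C)CC(C)C)O[C@@H]2[C@@](C)(O[Al](CC(C)C)CC(C)C)CCC=C | intermediate
24 | C9 lactol acetate (anomers) with 11β-acetate and free C3–OH | CC(=O)O[C@@H]1[C@H](C)C[C@@H](C(C)=C)[C@H]2[C@@H]1C(OC(C)=O)O[C@@H]2[C@@](C)(O)CCC=C | intermediate
25 | trimethyl(2-methylprop-2-en-1-yl)silane | CC(=C)C[Si](C)(C)C | starting material
26 | bicyclic oxocarbenium ion (C9=O+) | CC(=O)O[C@@H]1[C@H](C)C[C@@H](C(C)=C)[C@H]2[C@@H]1C=[O+][C@@H]2[C@@](C)(O)CCC=C | intermediate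
27 | cis-fused hydroisobenzofuran: C9 methallyl and C2 (C3) group both on the THF face opposite the cyclohexane; 11β-OAc, 12β-Me, 14α-isopropenyl | CC(=O)O[C@@H]1[C@H](C)C[C@@H](C(C)=C)[C@H]2[C@@H]1[C@H](CC(C)=C)O[C@@H]2[C@@](C)(O)CCC=C | intermediate
28 | tricycle: cyclohexane / THF / (6Z)-oxonene with free C3–OH and 14α-isopropenyl | CC(=O)O[C@@H]1[C@H](C)C[C@@H](C(C)=C)[C@H]2[C@@H]1[C@@H]1C/C(C)=C\CC[C@](C)(O)[C@H]2O1 | intermediate
29 | B-(C16-alkyl)-9-borabicyclo[3.3.1]nonane from 28 (15S) | CC(=O)O[C@@H]1[C@H](C)C[C@@H]([C@@H](C)CB3C4CCCC3CCC4)[C@H]2[C@@H]1[C@@H]1C/C(C)=C\CC[C@](C)(O)[C@H]2O1 | intermediate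
30 | tricyclic diol: C16 primary OH (15R), C3 tertiary OH | CC(=O)O[C@@H]1[C@H](C)C[C@@H]([C@@H](C)CO)[C@H]2[C@@H]1[C@@H]1C/C(C)=C\CC[C@](C)(O)[C@H]2O1 | intermediate
31 | C16 primary triflate of 30 | CC(=O)O[C@@H]1[C@H](C)C[C@@H]([C@@H](C)COS(=O)(=O)C(F)(F)F)[C@H]2[C@@H]1[C@@H]1C/C(C)=C\CC[C@](C)(O)[C@H]2O1 | intermediate
32 | 11-acetoxy-4-deoxyasbestinin D, (1S,2S,3S,6Z,9S,10R,11R,12R,14S,15R) | CC(=O)O[C@H]1[C@@H]2[C@@H]3[C@@H](C[C@H]1C)[C@@H](C)CO[C@@]1(C)CC/C=C(/C)C[C@@H]2O[C@@H]31 | target

**Step count**
Total steps: 15. Longest linear sequence: 14 (steps 1–5 and 7–15; step 6 is a one-step side branch).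

**Three steps most likely to fail**

Step 7 (the one-pot cascade). Risks are partial racemisation of the γ-position of butenolide 16, a stalled second Michael addition, and the wrong C12 epimer. The fallback sets out from 9 and comes back at 20, and builds the cyclohexane by a neutral, concerted Diels–Alder reaction instead. Aldehyde 9 is heated with commercial methyl 3-oxopentanoate (DMAP cat., toluene, 100 °C, then piperidinium acetate) to give the 3-propanoyl butenolide F1. Soft enolisation (TBSOTf, Et3N, −78 °C) gives the (Z)-2-silyloxy diene F2. Thermal cycloaddition with methyl vinyl ketone (toluene, 80 °C), anti to the C3 substituent, gives the silyl enol ether adduct F3, in which C12 follows from the Z enol ether geometry. TFA/anisole then DBU cleaves the silyl enol ether and the PMB ether and equilibrates C14, giving 20.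

Step 13 (ring-closing metathesis with the isopropenyl group present). The risk is a competing eight-membered carbocycle from the isopropenyl and butenyl groups. The fallback sets out from 20 and comes back at 28, and closes the ring before the isopropenyl group exists. Ketone 20 is protected (ethylene glycol, TMSOTf cat., −78 °C) as the dioxolane keto lactone F4. This is taken through borohydride reduction to the 11β-alcohol F5, reductive acetylation to the bis-acetate F6, methallylation to the methallyl tetrahydrofuran F7 and metathesis to the tricyclic ketal F8. PPTS in wet acetone frees the tricyclic methyl ketone F9, and Wittig methylenation then gives 28.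

Step 14 (C15 by substrate-controlled hydroboration). The risk is the wrong sense or a poor ratio at C15. The fallback sets out from 28 and comes back at 30, and switches from the uncatalysed four-centre addition to rhodium-catalysed hydroboration (catecholborane, Rh(PPh3)3Cl, THF). That process runs through Rh–H insertion and gives the complementary 1,2-induction on 1,1-disubstituted alkenes with an allylic stereocentre. The resulting catechol boronate F10 is oxidised (NaBO3) to 30.

**Further compounds**
F1 | step 7 | (5S)-3-propanoylfuran-2(5H)-one carrying the (S)-2-(PMB-oxy)hex-5-en-2-yl group at C5 | CCC(=O)C1=C[C@@H]([C@@](C)(OCc2ccc(OC)cc2)CCC=C)OC1=O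
F2 | step 7 | (Z)-tert-butyldimethylsilyl dienol ether of F1 (2-silyloxy diene) | C/C=C(\O[Si](C)(C)C(C)(C)C)C1=C[C@@H]([C@@](C)(OCc2ccc(OC)cc2)CCC=C)OC1=O
F3 | step 7 | Diels–Alder adduct: C10=C11 silyl enol ether, 12β-methyl, 14α-acetyl, PMB ether at C3 | CC(=O)[C@@H]1C[C@@H](C)C(O[Si](C)(C)C(C)(C)C)=C2C(=O)O[C@H]([C@@](C)(OCc3ccc(OC)cc3)CCC=C)[C@@H]12
F4 | step 13 | ethylene ketal (2-methyl-1,3-dioxolan-2-yl at C14) of keto lactone 20 | O=C1[C@H](C)C[C@@H](C3(C)OCCO3)[C@H]2[C@@H]1C(=O)O[C@@H]2[C@@](C)(O)CCC=C
F5 | step 13 | 11β-hydroxy lactone, ketal series | O[C@@H]1[C@H](C)C[C@@H](C3(C)OCCO3)[C@H]2[C@@H]1C(=O)O[C@@H]2[C@@](C)(O)CCC=C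
F6 | step 13 | C9 lactol acetate 11β-acetate, ketal series | CC(=O)O[C@@H]1[C@H](C)C[C@@H](C3(C)OCCO3)[C@H]2[C@@H]1C(OC(C)=O)O[C@@H]2[C@@](C)(O)CCC=C
F7 | step 13 | 2,9-cis C9-methallyl tetrahydrofuran, ketal series | CC(=O)O[C@@H]1[C@H](C)C[C@@H](C3(C)OCCO3)[C@H]2[C@@H]1[C@H](CC(C)=C)O[C@@H]2[C@@](C)(O)CCC=C
F8 | step 13 | tricyclic (6Z)-oxonene, ketal series | CC(=O)O[C@@H]1[C@H](C)C[C@@H](C3(C)OCCO3)[C@H]2[C@@H]1[C@@H]1C/C(C)=C\CC[C@](C)(O)[C@H]2O1
F9 | step 13 | tricyclic (6Z)-oxonene with 14α-acetyl | CC(=O)O[C@@H]1[C@H](C)C[C@@H](C(C)=O)[C@H]2[C@@H]1[C@@H]1C/C(C)=C\CC[C@](C)(O)[C@H]2O1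
F10 | step 14 | C16 catechol boronate of 28 (15S) | CC(=O)O[C@@H]1[C@H](C)C[C@@H]([C@@H](C)CB3Oc4ccccc4O3)[C@H]2[C@@H]1[C@@H]1C/C(C)=C\CC[C@](C)(O)[C@H]2O1
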